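**Retrosynthetic overview** (drimane numbering: C3 ketone, C4 gem-dimethyl, C5/C10 ring fusion, C9 bears C11H2O)
1. Target 17 ⇐ Mitsunobu ether bond C11–O between umbelliferone 16 and hydroxymethyl ketone 15.
2. 15 ⇐ carbonyl-ene hydroxymethylation of the 8,9-alkene of trans-decalone 14 (C9–C11 bond formed anti to the axial C10 methyl; alkene moves to 7,8).
3. 14 ⇐ reductive methylation of dienone 12 (sets the trans ring fusion and the C4 gem-dimethyl); 12 ⇐ aldol closure of ring A onto the C5 ketone.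
4. Side chain C1–C4 ⇐ Wittig homologation of the quaternary aldehyde 7, obtained from amide 6.
5. Ring B with quaternary C10 ⇐ auxiliary-controlled Birch reduction–methylation of benzamide 4 (from 2-methoxy-5-methylbenzoic acid); ring B is the former arene, ring A is formed second.

Assumption: the (S)-auxiliary 2 directs methylation in step 2 to the (R)-quaternary carbon drawn in 6 (attack anti to the methoxymethyl arm of the chelated enolate); if the sense is opposite, the enantiomeric auxiliary is used and nothing else changes.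

**Route**

Step 1
Reactants: 1 2-methoxy-5-methylbenzoic acid; 2 (S)-2-(methoxymethyl)pyrrolidine
Product: 4 [(2S)-2-(methoxymethyl)pyrrolidin-1-yl](2-methoxy-5-methylphenyl)methanone, via acid chloride 3 (not isolated)
Conditions: (COCl)2, cat. DMF, CH2Cl2, 0 → 25 °C; then 2, Et3N, CH2Cl2, 0 °C
Reagents that add atoms: none
Why: Acyl chloride formation followed by amidation attaches the chiral auxiliary; no stereocenter is formed.

Step 2
Reactants: 4 [(2S)-2-(methoxymethyl)pyrrolidin-1-yl](2-methoxy-5-methylphenyl)methanone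
Product: 6 [(2S)-2-(methoxymethyl)pyrrolidin-1-yl][(1R)-2-methoxy-1,5-dimethylcyclohexa-2,5-dien-1-yl]methanone, via potassium amide enolate 5 (not isolated)
Conditions: K (2.2 equiv), NH3(l)/THF, t-BuOH (1.0 equiv), −78 °C; then MeI (3 equiv), −78 → 25 °C
Reagents that add atoms: methyl iodide, CI
Why: Auxiliary-controlled Birch reduction–alkylation: the carboxamide directs ipso/para reduction to the chelated enolate 5, which is C-methylated anti to the methoxymethyl arm, breaking aromaticity and setting the quaternary carbon (future C10) as R while leaving the enol ether (masked C5 ketone) and the methyl-bearing alkene (future C8=C9) in place.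

Step 3
Reactants: 6 [(2S)-2-(methoxymethyl)pyrrolidin-1-yl][(1R)-2-methoxy-1,5-dimethylcyclohexa-2,5-dien-1-yl]methanone
Product: 7 (1R)-2-methoxy-1,5-dimethylcyclohexa-2,5-diene-1-carbaldehyde
Conditions: Cp2Zr(H)Cl (1.8 equiv), THF, 25 °C, 30 min; aqueous work-up
Reagents that add atoms: none
Why: Partial reduction of a tertiary amide by Cp2Zr(H)Cl stops at the zirconated hemiaminal, which releases the aldehyde and the auxiliary on work-up; the non-enolizable quaternary center cannot epimerize.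

Step 4
Reactants: 7 (1R)-2-methoxy-1,5-dimethylcyclohexa-2,5-diene-1-carbaldehyde; 8 1-(triphenylphosphoranylidene)butan-2-one
Product: 9 (1E)-1-[(1R)-2-methoxy-1,5-dimethylcyclohexa-2,5-dien-1-yl]pent-1-en-3-one
Conditions: toluene, 100 °C
Reagents that add atoms: none
Why: Wittig olefination of a non-enolizable aldehyde with a stabilized ylide gives the E-enone and brings in C2–C4 plus the first C4 methyl; no stereocenter is touched.

Step 5
Reactants: 9 (1E)-1-[(1R)-2-methoxy-1,5-dimethylcyclohexa-2,5-dien-1-yl]pent-1-en-3-one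
Product: 10 1-[(1R)-2-methoxy-1,5-dimethylcyclohexa-2,5-dien-1-yl]pentan-3-one
Conditions: Cu(OAc)2 (5 mol%), 1,2-bis(diphenylphosphino)benzene (5 mol%), (EtO)2MeSiH (2 equiv), t-BuOH (2 equiv), toluene, 25 °C
Reagents that add atoms: none
Why: Copper hydride 1,4-reduction saturates only the enone C=C, leaving the enol ether and the trisubstituted alkene, so that the chain can reach C5 for ring closure.

Step 6
Reactants: 10 1-[(1R)-2-methoxy-1,5-dimethylcyclohexa-2,5-dien-1-yl]pentan-3-one
Product: 12 (4aR)-1,4a,6-trimethyl-4,4a,7,8-tetrahydronaphthalen-2(3H)-one, via diketone 11 (not isolated)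
Conditions: 1 M aq HCl, THF, 25 °C; then KOH, MeOH, 65 °C
Reagents that add atoms: none
Why: Enol ether hydrolysis unmasks the C5 ketone, and an intramolecular aldol condensation (Robinson-type closure) of the ethyl ketone forms ring A as the 4-methyl enone; the 8,9-alkene cannot move into conjugation past the quaternary C10.

Step 7
Reactants: 12 (4aR)-1,4a,6-trimethyl-4,4a,7,8-tetrahydronaphthalen-2(3H)-one
Product: 14 (4aR,8aR)-1,1,4a,6-tetramethyl-3,4,4a,7,8,8a-hexahydronaphthalen-2(1H)-one, via lithium enolate 13 (not isolated)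
Conditions: Li (2.2 equiv), NH3(l)/THF, t-BuOH (1.0 equiv), −78 °C; then MeI (5 equiv), −78 → −33 °C
Reagents that add atoms: methyl iodide, CI
Why: Dissolving-metal reductive alkylation of the enone: axial protonation at C5 gives the trans-fused enolate (C5–H anti to the C10 methyl), which is methylated regiospecifically at C4 to give the gem-dimethyl ketone; the isolated alkene is not reduced.

Step 8
Reactants: 14 (4aR,8aR)-1,1,4a,6-tetramethyl-3,4,4a,7,8,8a-hexahydronaphthalen-2(1H)-one
Product: 15 (4aS,5R,8aR)-5-(hydroxymethyl)-1,1,4a,6-tetramethyl-3,4,4a,5,8,8a-hexahydronaphthalen-2(1H)-one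
Conditions: paraformaldehyde, Me2AlCl (2.0 equiv), CH2Cl2, 0 → 25 °C
Reagents that add atoms: formaldehyde (from paraformaldehyde), C=O
Why: Lewis-acid carbonyl-ene reaction: formaldehyde bonds to the less substituted alkene carbon C9 on the face anti to the axial C10 methyl (sets C9 with the axial CH2OH), and transfer of the aligned axial C7–H moves the alkene to C7=C8.

Step 9
Reactants: 15 (4aS,5R,8aR)-5-(hydroxymethyl)-1,1,4a,6-tetramethyl-3,4,4a,5,8,8a-hexahydronaphthalen-2(1H)-one; 16 umbelliferone (7-hydroxy-2H-chromen-2-one)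
Product: 17 7-{[(1R,4aR,8aS)-2,5,5,8a-tetramethyl-6-oxo-1,4,4a,5,6,7,8,8a-octahydronaphthalen-1-yl]methoxy}-2H-chromen-2-one
Conditions: PPh3, DIAD, THF, 0 → 25 °C
Reagents that add atoms: none
Why: Mitsunobu etherification of the primary alcohol with the acidic phenol forms the aryl ether at C11 without touching any stereocenter or the ketone.

**Compound list**
1 | 2-methoxy-5-methylbenzoic acid | COc1ccc(C)cc1C(=O)O | starting material
2 | (S)-2-(methoxymethyl)pyrrolidine | COC[C@@H]1CCCN1 | starting material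
3 | 2-methoxy-5-methylbenzoyl chloride | COc1ccc(C)cc1C(=O)Cl | intermediate
4 | [(2S)-2-(methoxymethyl)pyrrolidin-1-yl](2-methoxy-5-methylphenyl)methanone | COC[C@@H]1CCCN1C(=O)c1cc(C)ccc1OC | intermediate
5 | potassium [(2S)-2-(methoxymethyl)pyrrolidin-1-yl](6-methoxy-3-methylcyclohexa-2,5-dien-1-ylidene)methanolate | COC[C@@H]1CCCN1C([O-])=C1C=C(C)CC=C1OC.[K+] | intermediate
6 | [(2S)-2-(methoxymethyl)pyrrolidin-1-yl][(1R)-2-methoxy-1,5-dimethylcyclohexa-2,5-dien-1-yl]methanone | COC[C@@H]1CCCN1C(=O)[C@]1(C)C=C(C)CC=C1OC | intermediate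
7 | (1R)-2-methoxy-1,5-dimethylcyclohexa-2,5-diene-1-carbaldehyde | O=C[C@]1(C)C=C(C)CC=C1OC | intermediate
8 | 1-(triphenylphosphoranylidene)butan-2-one | CCC(=O)C=P(c1ccccc1)(c1ccccc1)c1ccccc1 | starting material
9 | (1E)-1-[(1R)-2-methoxy-1,5-dimethylcyclohexa-2,5-dien-1-yl]pent-1-en-3-one | CCC(=O)/C=C/[C@]1(C)C=C(C)CC=C1OC | intermediate
10 | 1-[(1R)-2-methoxy-1,5-dimethylcyclohexa-2,5-dien-1-yl]pentan-3-one | CCC(=O)CC[C@]1(C)C=C(C)CC=C1OC | intermediate
11 | (2R)-2,4-dimethyl-2-(3-oxopentyl)cyclohex-3-en-1-one | CCC(=O)CC[C@]1(C)C=C(C)CCC1=O | intermediate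
12 | (4aR)-1,4a,6-trimethyl-4,4a,7,8-tetrahydronaphthalen-2(3H)-one | CC1=C2CCC(C)=C[C@@]2(C)CCC1=O | intermediate
13 | lithium (4aR,8aR)-1,4a,6-trimethyl-3,4,4a,7,8,8a-hexahydronaphthalen-2-olate | CC1=C[C@@]2(C)CCC([O-])=C(C)[C@@H]2CC1.[Li+] | intermediate
14 | (4aR,8aR)-1,1,4a,6-tetramethyl-3,4,4a,7,8,8a-hexahydronaphthalen-2(1H)-one | CC1=C[C@@]2(C)CCC(=O)C(C)(C)[C@@H]2CC1 | intermediate
15 | (4aS,5R,8aR)-5-(hydroxymethyl)-1,1,4a,6-tetramethyl-3,4,4a,5,8,8a-hexahydronaphthalen-2(1H)-one | CC1=CC[C@H]2C(C)(C)C(=O)CC[C@]2(C)[C@@H]1CO | intermediate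
16 | umbelliferone (7-hydroxy-2H-chromen-2-one) | Oc1ccc2ccc(=O)oc2c1 | starting material
17 | 7-{[(1R,4aR,8aS)-2,5,5,8a-tetramethyl-6-oxo-1,4,4a,5,6,7,8,8a-octahydronaphthalen-1-yl]methoxy}-2H-chromen-2-one | CC1=CC[C@H]2C(C)(C)C(=O)CC[C@]2(C)[C@@H]1COc1ccc2ccc(=O)oc2c1 | target

**Step count and risks**
Total steps: 9. Longest linear sequence: 9 (from 1).

Steps most likely to fail:

Step 8. The ene reaction can transfer hydrogen from the C8 methyl instead of C7–H and give the exocyclic 8(12)-alkene, quite possibly as a major product, or it can stall at the hindered C9. The fallback sets out from 14. Allylic oxidation at C7 (CrO3, 3,5-dimethylpyrazole, CH2Cl2, −20 °C) gives the enedione (4aR,8aR)-1,1,4a,6-tetramethyl-3,4,4a,8a-tetrahydronaphthalene-2,7(1H,8H)-dione F1. Copper-catalysed 1,4-addition of (i-PrO)Me2SiCH2MgCl (CuBr·SMe2, THF, −40 °C), again anti to the axial methyl, with trapping of the enolate by N-(5-chloropyridin-2-yl)triflimide, gives the enol triflate (1S,4aR,8aS)-1-{[dimethyl(propan-2-yloxy)silyl]methyl}-2,5,5,8a-tetramethyl-6-oxo-1,4,4a,5,6,7,8,8a-octahydronaphthalen-3-yl trifluoromethanesulfonate F2. Reduction with Pd(OAc)2, PPh3, HCO2H and Bu3N in DMF at 60 °C fixes the 7,8-alkene in the silane (4aS,5R,8aR)-5-{[dimethyl(propan-2-yloxy)silyl]methyl}-1,1,4a,6-tetramethyl-3,4,4a,5,8,8a-hexahydronaphthalen-2(1H)-one F3. Tamao oxidation (H2O2, KF, KHCO3, THF/MeOH) then gives 15, where the route is rejoined.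

Step 3. The amide sits on a quaternary carbon and may react slowly or over-reduce. The fallback sets out from 6. LiH2N·BH3 (THF, 0 → 25 °C) reduces the amide to the primary alcohol [(1S)-2-methoxy-1,5-dimethylcyclohexa-2,5-dien-1-yl]methanol F4 with release of 2. Oxidation with SO3·pyridine, DMSO and Et3N gives 7, where the route is rejoined.

Step 2. Facial control by the auxiliary may be incomplete on this 5-methyl substrate, or may run in the opposite sense. The fallback sets out from 1. Birch reduction–methylation of the free acid (Li, NH3/THF, −78 °C; then MeI) gives racemic 2-methoxy-1,5-dimethylcyclohexa-2,5-diene-1-carboxylic acid F5. Amidation with 2 (1-chloro-N,N,2-trimethylprop-1-en-1-amine, then 2 and Et3N) gives 6 together with its diastereomer [(2S)-2-(methoxymethyl)pyrrolidin-1-yl][(1S)-2-methoxy-1,5-dimethylcyclohexa-2,5-dien-1-yl]methanone F6, which is removed by chromatography. The route is rejoined at 6.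

**Further compounds**
F1 | step 8 | (4aR,8aR)-1,1,4a,6-tetramethyl-3,4,4a,8a-tetrahydronaphthalene-2,7(1H,8H)-dione | CC1=C[C@@]2(C)CCC(=O)C(C)(C)[C@@H]2CC1=O
F2 | step 8 | (1S,4aR,8aS)-1-{[dimethyl(propan-2-yloxy)silyl]methyl}-2,5,5,8a-tetramethyl-6-oxo-1,4,4a,5,6,7,8,8a-octahydronaphthalen-3-yl trifluoromethanesulfonate | CC1=C(OS(=O)(=O)C(F)(F)F)C[C@H]2C(C)(C)C(=O)CC[C@]2(C)[C@@H]1C[Si](C)(C)OC(C)C
F3 | step 8 | (4aS,5R,8aR)-5-{[dimethyl(propan-2-yloxy)silyl]methyl}-1,1,4a,6-tetramethyl-3,4,4a,5,8,8a-hexahydronaphthalen-2(1H)-one | CC1=CC[C@H]2C(C)(C)C(=O)CC[C@]2(C)[C@@H]1C[Si](C)(C)OC(C)C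
F4 | step 3 | [(1S)-2-methoxy-1,5-dimethylcyclohexa-2,5-dien-1-yl]methanol | OC[C@]1(C)C=C(C)CC=C1OC
F5 | step 2 | rac-2-methoxy-1,5-dimethylcyclohexa-2,5-diene-1-carboxylic acid | COC1=CCC(C)=CC1(C)C(=O)O
F6 | step 2 | [(2S)-2-(methoxymethyl)pyrrolidin-1-yl][(1S)-2-methoxy-1,5-dimethylcyclohexa-2,5-dien-1-yl]methanone | COC[C@@H]1CCCN1C(=O)[C@@]1(C)C=C(C)CC=C1OC
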